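The earlier runs and the new flask stem from a simulated flask for substances that don't exist; noise was put on by code.

Every starting complex charged stays somewhere, so the two readings and the unread gap add to 100 per cent. The flasks and questions:

| flask | starting complex | incoming ligand | leaving ligand | remark | time |
|---|---|---|---|---|---|
| larch | 0.050 M | 0.050 M | 0.25 M | run made earlier |  |
| cedar | 0.034 M | 0.050 M | 0.25 M | run made earlier |  |
| oak | 0.075 M | 0.050 M | 0.25 M | run made earlier |  |
| ash | 0.050 M | 0.050 M | 0.50 M | run made earlier |  |
| north-west | 0.050 M | 0.0500 M (fed, over 25.0 h) | 0.250 M | a stirred flask in which incoming ligand is dosed at a steady rate over 25.0 h without added volume, worked up at 25 h | 25 h |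
| north-east | 0.050 M (fed, over 25.0 h) | 0.0500 M | 0.250 M | a stirred flask in which starting complex is dosed at a steady rate over 25.0 h without added volume, worked up at 25 h | 25 h |
| north | 0.050 M | 0.0500 M | 0.250 M | everything together in a closed stirred flask, run for 25 h | 25 h |
| south-west | 0.050 M | 0.0500 M | 0.250 M | a single well-mixed tank run continuously and read at steady state, 25 h in it on average |  |

- larch (time / h: complex with one exchanged / %, starting complex / %): 2.00: 16.3, 77.7; 3.00: 21.3, 69.9; 5.00: 29.3, 57.4; 8.00: 37.2, 43.6; 10.0: 39.2, 38.1; 15.0: 43.5, 27.8; 25.0: 44.7, 17.2
- cedar (time / h: complex with one exchanged / %, starting complex / %): 3.00: 23.0, 70.4; 6.00: 34.2, 50.2; 8.00: 37.8, 41.7; 12.0: 44.3, 29.1; 15.0: 44.6, 22.2; 20.0: 46.6, 15.8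
- oak (time / h: complex with one exchanged / %, starting complex / %): 1.50: 12.3, 83.2; 2.50: 18.3, 75.3; 4.00: 22.9, 64.5; 6.00: 29.7, 55.1; 8.00: 33.7, 48.5; 12.0: 37.8, 37.1; 20.0: 40.6, 27.2
- ash (time / h: complex with one exchanged / %, starting complex / %): 4.00: 26.2, 63.2; 8.00: 35.9, 43.6; 12.0: 42.4, 32.5; 15.0: 43.1, 26.8; 20.0: 44.6, 21.7

(scatter of a reading: 0.5 percentage points)

- the stated concentrations are those of everything mixed, before any reaction; amounts are the same in each set-up
- the feed brings no volume worth counting
- the earlier runs were made in a closed, stirred flask

- the set-up with the highest amount of complex with one exchanged at the outlet or at the end, in percent of the starting complex put in ("none" if the first two lie within 2 percentage points) (north-west / north-east / north / south-west / none)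
- amount of complex with one exchanged at the outlet or at the end, in percent of the starting complex put in, north-west
- amount of complex with one exchanged at the outlet or at the end, in percent of the starting complex put in, north-east
- amount of complex with one exchanged at the outlet or at the end, in percent of the starting complex put in, north
- amount of complex with one exchanged at the outlet or at the end, in percent of the starting complex put in, south-west

What does the gap show? In larch at 2.00 h it grows at 0.0300 h⁻¹, and in oak, with more complex, at 0.0300 h⁻¹. I read this as a leak, though it may hold further-exchanged complex too.

And the exchange? Larch loses starting complex at 0.126 h⁻¹, so the rest, 0.0962 h⁻¹, is the exchange. That is only an average over the first stretch, since larch charges 0.050 M of ligand against 0.050 M of complex and the ligand falls as it reacts.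

Does it need ligand? I take it to be proportional to ligand. Oak, charged with more complex than cedar but the same ligand, keeps 27.2% at 20.0 h against 15.8% in cedar at 20.0 h.

So what carries over? My estimate from the larch average is 0.0156 M: this is the balance level, the ligand concentration at which exchange and leak take equal shares.

Is north-west starved, then? If dosing equalled uptake with complex at its charge, the ligand would stand at 0.0208 M, which is above the balance level, so exchange would take 57.1%. The ligand must first climb from zero, so this is a rough figure.

The forecast names north and gives 24% for north-west, 36% for north-east, 45% for north and 32% for south-west, with north-west “starved, so the leak wins”. My reckoning differs there: I expect north-west above 24%.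

The flask gives 32.4%, 34.3%, 44.9% and 29.3% in that order, and north is best.

    starting complex ⇌ dormant form (K = 3.10, k = 7.93 × 10⁻⁶ s⁻¹)
    complex with two exchanged + incoming ligand → leaving ligand + complex with three exchanged (k = 4.68 × 10⁻⁴ L mol⁻¹ s⁻¹)
    complex with one exchanged + incoming ligand → leaving ligand + complex with two exchanged (k = 2.10 × 10⁻⁴ L mol⁻¹ s⁻¹)
    starting complex + incoming ligand → leaving ligand + complex with one exchanged (k = 5.80 × 10⁻⁴ L mol⁻¹ s⁻¹)

In north, at charged concentrations, the first exchange alone has a half-life of 6.6 h, shorter than the 24 h of the forward step to dormant form alone. North-west, reckoned above the balance level, gave 8.4 percentage points more than the forecast. In north-east the complex first meets ligand at 0.0500 M, which gives exchange a share of 76.2%, and that flask gave 34.3%.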